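**Retrosynthetic overview**

1. Target 32 ⇐ methoxide opening and O‑acetylation of enol lactone 30, a temporary C18–O–C19 ring that fixes the (Z)‑enol acetate ⇐ aldehyde acid 29 ⇐ ten‑membered silyl enol ether 28.
2. 28 ⇐ [1,7]‑H shift (C19→C10) of triene 27 ⇐ conrotatory 6π opening of cis‑decalin diene 26. Enabling feature: the array C19=C5–C4=C3–C2=C1–C10H2 of the cyclodecatriene is the ring‑opened, hydrogen‑shifted valence isomer of a cis‑bicyclo[4.4.0]deca‑2,4‑diene, so C5 and C10 can be joined by a temporary bond that folds the ten‑membered ring into rings A (C1–C5, C10) and B (C5–C10).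
3. 26 ⇐ enone 17 (carbonyl transposition, triflate carbonylation, B‑alkyl Suzuki coupling with 3‑bromofuran) ⇐ key step: ring B closed at C9–C10 by intramolecular allylsilane addition to the dienone 16, where C8 chooses between the two diastereotopic enone carbons.
4. 16 ⇐ benzoic acid 11 (Birch reductive alkylation) + iodide 10 ⇐ Ni‑catalysed ring opening of dihydropyran 7 ⇐ half‑ester 1.
5. Ring order: ring A (from benzoic acid) → ring B (step 10) → C5–C10 cleaved to the ten‑membered ring (step 17) → temporary enol lactone (step 19) → opened (step 20).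

Key step: step 10

Remark: positions are named by clerodane numbering (ring C1–C10, side chain C11/C12, methyls C17/C20, carboxyl C18, oxygenated carbon C19); 1, 11 and 24 are taken as catalogue chemicals.

**Route**

Step 1
Reactants: 1 methyl hydrogen (3R)-3-methylpentanedioate
Product: 3 (4R)-4-methyltetrahydro-2H-pyran-2-one, via hydroxy ester 2 (not isolated)
Conditions: BH3·SMe2, THF, 0 °C → rt; then TsOH (cat.), PhMe, rt
Reagents that add atoms: none
Why: Borane reduces the carboxylic acid chemoselectively beside the ester, and acid‑catalysed lactonisation of the hydroxy ester (chemoselective borane reduction, then transesterification) should give the δ‑lactone with the future C8 centre untouched.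

Step 2
Reactants: 3 (4R)-4-methyltetrahydro-2H-pyran-2-one
Product: 5 (3S,4R)-3,4-dimethyltetrahydro-2H-pyran-2-one, via lithium enolate 4 (not isolated)
Conditions: LDA, THF, −78 °C; then MeI, −78 → −40 °C
Reagents that add atoms: iodomethane, CI
Why: Lactone enolate alkylation should place the new methyl (future C20) trans to the C4 methyl by approach anti to it; this centre is erased in step 3.

Step 3
Reactants: 5 (3S,4R)-3,4-dimethyltetrahydro-2H-pyran-2-one
Product: 7 (4R)-4,5-dimethyl-3,4-dihydro-2H-pyran, via lactol 6 (not isolated)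
Conditions: DIBAL-H, CH2Cl2, −78 °C; then MsCl, Et3N, CH2Cl2, 0 → 40 °C
Reagents that add atoms: none
Why: Half‑reduction to the lactol and elimination of its mesylate through the oxocarbenium ion (lactol dehydration) should give the cyclic enol ether, locking the future C9=C11 bond in a ring with C8 cis to oxygen.

Step 4
Reactants: 7 (4R)-4,5-dimethyl-3,4-dihydro-2H-pyran
Product: 8 (3R,4Z)-3,4-dimethyl-6-(trimethylsilyl)hex-4-en-1-ol
Conditions: Me3SiCH2MgCl (3 equiv), NiCl2(dppp) (5 mol %), PhMe, 80 °C
Reagents that add atoms: (trimethylsilyl)methylmagnesium chloride, C[Si](C)(C)C[Mg]Cl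
Why: Nickel‑catalysed Kumada‑type cross‑coupling at the enol ether C(sp2)–O bond is stereoretentive, so ring opening should deliver the (Z)‑allylsilane (CH2SiMe3 cis to C8) and the C6 alkoxide in one operation.

Step 5
Reactants: 8 (3R,4Z)-3,4-dimethyl-6-(trimethylsilyl)hex-4-en-1-ol
Product: 10 [(2Z,4R)-6-iodo-3,4-dimethylhex-2-en-1-yl]trimethylsilane, via mesylate 9 (not isolated)
Conditions: MsCl, Et3N, CH2Cl2, 0 °C; then NaI, acetone, 50 °C
Reagents that add atoms: methanesulfonyl chloride, CS(=O)(=O)Cl (atoms in 9 only); sodium iodide, [Na+].[I-]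
Why: Mesylation and Finkelstein substitution give the primary iodide under conditions free of acid and of electrophilic iodine, which the allylsilane would not survive.

Step 6
Reactants: 11 benzoic acid; 10 [(2Z,4R)-6-iodo-3,4-dimethylhex-2-en-1-yl]trimethylsilane
Product: 13 1-[(3R,4Z)-3,4-dimethyl-6-(trimethylsilyl)hex-4-en-1-yl]cyclohexa-2,5-diene-1-carboxylic acid, via dilithium dianion 12 (not isolated)
Conditions: Li, NH3(l)/THF, −78 °C; then 10, −78 → −33 °C; NH4Cl, dil. HCl
Reagents that add atoms: none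
Why: Birch reduction of benzoate gives the enediolate dianion, which is alkylated at the ipso carbon by the primary iodide (Birch reductive alkylation), creating the quaternary but still prochiral C5 flanked by two identical vinyl arms.

Step 7
Reactants: 13 dienoic acid
Product: 14 {1-[(3R,4Z)-3,4-dimethyl-6-(trimethylsilyl)hex-4-en-1-yl]cyclohexa-2,5-dien-1-yl}methanol
Conditions: LiAlH4, Et2O, 0 °C → rt
Reagents that add atoms: none
Why: Lithium aluminium hydride reduction of the acid should give the neopentyl C19 alcohol.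

Step 8
Reactants: 14 dienyl methanol
Product: 15 TBS ether of 14
Conditions: TBSCl, imidazole, CH2Cl2, rt
Reagents that add atoms: tert-butyldimethylsilyl chloride, CC(C)(C)[Si](C)(C)Cl
Why: Standard silylation protects the C19 hydroxyl, which as a free alkoxide would be lost from the later dienone by retro‑aldol aromatisation.

Step 9
Reactants: 15 TBS ether
Product: 16 4-{[(tert-butyldimethylsilyl)oxy]methyl}-4-[(3R,4Z)-3,4-dimethyl-6-(trimethylsilyl)hex-4-en-1-yl]cyclohexa-2,5-dien-1-one
Conditions: t-BuOOH (5 equiv), Rh2(cap)4 (1 mol %), K2CO3, CH2Cl2, rt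
Reagents that add atoms: tert-butyl hydroperoxide, CC(C)(C)OO
Why: Rhodium‑catalysed tert‑butyl hydroperoxide allylic oxidation proceeds by hydrogen abstraction and should select the doubly allylic ring CH2, giving the symmetric 4,4‑disubstituted cyclohexa‑2,5‑dienone.

Step 10
Reactants: 16 dienone
Product: 17 (4aS,7R,8S,8aR)-4a-{[(tert-butyldimethylsilyl)oxy]methyl}-8-ethenyl-7,8-dimethyl-4a,5,6,7,8,8a-hexahydronaphthalen-2(1H)-one
Conditions: EtAlCl2 (1.5 equiv), PhMe, −78 → −20 °C; aq. NaHCO3
Reagents that add atoms: none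
Why: Intramolecular Hosomi–Sakurai conjugate addition: EtAlCl2 activates the cross‑conjugated dienone, the allylsilane attacks C10 through its γ‑carbon C9 anti to silicon (SE2′), and loss of Me3Si from the β‑silyl cation leaves the C9 vinyl group and an aluminium enolate that is protonated on work‑up. The closest known reaction type is the Lewis‑acid‑promoted intramolecular allylsilane addition to enones and 4,4‑disubstituted cyclohexadienones used for vinyl‑substituted ring annulation. Ring B (C5–C6–C7–C8–C9–C10) closes in a 6‑exo‑trig mode on the enone, which can only give the cis ring fusion. C9 is set by a chair transition state with the C8 methyl equatorial and C8–H eclipsing the C9=C11 bond, the only rotamer free of A(1,3) strain with the (Z)‑CH2SiMe3 group, so the vinyl group becomes equatorial and C20 axial (C17/C20 cis). C5 and C10 are set because the same chair can reach only one of the two diastereotopic enone β‑carbons. The step needs 1,4‑ over 1,2‑addition (1,2 would require an eight‑membered ring) and attack through C9, not C12 (β‑silicon effect).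

Step 11
Reactants: 17 cis-fused vinyl enone
Product: 18 3,4-epoxide of 17
Conditions: 30% H2O2, NaOH (cat.), MeOH, 0 °C
Reagents that add atoms: hydrogen peroxide, OO
Why: Weitz–Scheffer nucleophilic epoxidation attacks only the electron‑poor C3=C4 bond; the two new centres (C3, C4) are set by approach to the less hindered face and are removed again in steps 12 and 13.

Step 12
Reactants: 18 epoxy ketone
Product: 19 allylic alcohol (C4–OH and C2=C3)
Conditions: N2H4·H2O, AcOH (cat.), MeOH, 0 °C → rt, under Ar
Reagents that add atoms: none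
Why: Wharton transposition (hydrazone, vinyl diazene, loss of N2) should move the oxygen from C2 to C4 and the double bond to C2=C3; the C4 carbinol configuration follows the epoxide and is irrelevant.

Step 13
Reactants: 19 allylic alcohol
Product: 20 (4aR,5S,6R,8aS)-8a-{[(tert-butyldimethylsilyl)oxy]methyl}-5-ethenyl-5,6-dimethyl-4a,5,6,7,8,8a-hexahydronaphthalen-1(4H)-one
Conditions: Dess–Martin periodinane, NaHCO3, CH2Cl2, rt
Reagents that add atoms: none
Why: Dess–Martin oxidation of the allylic alcohol gives the transposed enone with the carbonyl on C4.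

Step 14
Reactants: 20 transposed enone
Product: 22 dienyl triflate, via potassium dienolate 21 (not isolated)
Conditions: KHMDS, THF, −78 °C; then PhNTf2, −78 → 0 °C
Reagents that add atoms: N-phenylbis(trifluoromethanesulfonimide), FC(F)(F)S(=O)(=O)N(c1ccccc1)S(=O)(=O)C(F)(F)F
Why: C5 is quaternary, so KHMDS can only remove the γ‑hydrogen at C1, and O‑triflation of the linear dienolate (enol triflate formation) should give the 1,3‑dienyl triflate with the cis ring fusion intact.

Step 15
Reactants: 22 dienyl triflate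
Product: 23 2-(trimethylsilyl)ethyl dienoate (C9 vinyl)
Conditions: CO (1 atm), Pd(OAc)2/dppf (5 mol %), Et3N, Me3SiCH2CH2OH, DMF, 60 °C
Reagents that add atoms: carbon monoxide, [C-]#[O+]; 2-(trimethylsilyl)ethanol, C[Si](C)(C)CCO
Why: Palladium‑catalysed alkoxycarbonylation of the dienyl triflate introduces C18 as a fluoride‑labile ester and completes the C1=C2–C3=C4 dienoate.

Step 16
Reactants: 23 vinyl dienoate; 24 3-bromofuran
Product: 26 cis-decalin diene bearing the 2-(furan-3-yl)ethyl chain, via B-alkyl-9-BBN borane 25 (not isolated)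
Conditions: 9-BBN-H, THF, rt; then 24, Pd(dppf)Cl2 (5 mol %), aq. K3PO4, DMF, 50 °C
Reagents that add atoms: 9-BBN-H, B1C2CCCC1CCC2 (boron in 25 only)
Why: 9‑BBN hydroborates the monosubstituted vinyl group in preference to the conjugated dienoate, and B‑alkyl Suzuki–Miyaura coupling with 3‑bromofuran completes the 2‑(furan‑3‑yl)ethyl chain.

Step 17
Reactants: 26 cis-decalin diene
Product: 28 ten-membered silyl enol ether, via seco-triene 27 (not isolated)
Conditions: hν (300 nm), Et2O, −40 °C; then 45 °C in the dark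
Reagents that add atoms: none
Why: Photochemical conrotatory 6π electrocyclic opening of the cyclohexadiene (provitamin D to previtamin D type) from the favoured conformer, in which quasi‑axial C19 and C9 rotate inward, should give the (4E)‑triene 27, whose thermal antarafacial [1,7]‑hydrogen shift from C19 to C10 (previtamin D to vitamin D type) forms the ring‑cis C1=C2 and C3=C4 bonds and erases the C5 and C10 stereocentres.

Step 18
Reactants: 28 silyl enol ether
Product: 29 aldehyde acid (C5 epimers)
Conditions: TBAF (3 equiv), THF, 0 °C → rt; dil. HCl work-up (pH 4)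
Reagents that add atoms: none
Why: Fluoride cleaves the silyl enol ether and, by β‑elimination, the 2‑(trimethylsilyl)ethyl ester; C‑protonation gives the aldehyde, whose new C5 centre is uncontrolled and removed again in step 19.

Step 19
Reactants: 29 aldehyde acid
Product: 30 18,19-enol lactone
Conditions: EDC·HCl, Et3N, DMAP (cat.), CH2Cl2, 0 °C → rt
Reagents that add atoms: none
Why: Carbodiimide activation and O‑acylation by the aldehyde enol (enol lactonisation of a γ‑oxo acid) close a five‑membered ring that can only form with the enol oxygen cis to C4, so the temporary lactone fixes the C5=C19 geometry.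

Step 20
Reactants: 30 enol lactone
Product: 32 target CNP0318171.1, via lithium Z-enolate 31 (not isolated)
Conditions: LiOMe (1.05 equiv), THF, −78 °C; then Ac2O (3 equiv), −78 → 0 °C
Reagents that add atoms: lithium methoxide, [Li+].[O-]C; acetic anhydride, CC(=O)OC(C)=O
Why: Methoxide opens the activated enol lactone by acyl substitution to the methyl ester and the lithium (Z)‑enolate, whose O‑acetylation (enolate trapping) retains the ring‑imposed geometry and should give the (5(19)Z)‑enol acetate.

**Compound list**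

1 | methyl hydrogen (3R)-3-methylpentanedioate | COC(=O)C[C@H](C)CC(=O)O | starting material
2 | methyl (3R)-5-hydroxy-3-methylpentanoate | COC(=O)C[C@H](C)CCO | intermediate
3 | (4R)-4-methyltetrahydro-2H-pyran-2-one | O=C1C[C@H](C)CCO1 | intermediate
4 | lithium (4R)-4-methyl-5,6-dihydro-4H-pyran-2-olate | [Li+].[O-]C1=C[C@H](C)CCO1 | intermediate
5 | (3S,4R)-3,4-dimethyltetrahydro-2H-pyran-2-one (trans) | O=C1[C@@H](C)[C@H](C)CCO1 | intermediate
6 | (3S,4R)-3,4-dimethyltetrahydro-2H-pyran-2-ol (both anomers) | OC1[C@@H](C)[C@H](C)CCO1 | intermediate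
7 | (4R)-4,5-dimethyl-3,4-dihydro-2H-pyran | CC1=COCC[C@H]1C | intermediate
8 | (3R,4Z)-3,4-dimethyl-6-(trimethylsilyl)hex-4-en-1-ol | C[Si](C)(C)C/C=C(C)\[C@H](C)CCO | intermediate
9 | (3R,4Z)-3,4-dimethyl-6-(trimethylsilyl)hex-4-en-1-yl methanesulfonate | C[Si](C)(C)C/C=C(C)\[C@H](C)CCOS(C)(=O)=O | intermediate
10 | [(2Z,4R)-6-iodo-3,4-dimethylhex-2-en-1-yl]trimethylsilane | C[Si](C)(C)C/C=C(C)\[C@H](C)CCI | intermediate
11 | benzoic acid | OC(=O)c1ccccc1 | starting material
12 | dilithium (cyclohexa-2,5-dien-1-ylidene)methanediolate | [Li+].[Li+].[O-]C([O-])=C1C=CCC=C1 | intermediate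
13 | 1-[(3R,4Z)-3,4-dimethyl-6-(trimethylsilyl)hex-4-en-1-yl]cyclohexa-2,5-diene-1-carboxylic acid | OC(=O)C1(CC[C@@H](C)/C(C)=C\C[Si](C)(C)C)C=CCC=C1 | intermediate
14 | {1-[(3R,4Z)-3,4-dimethyl-6-(trimethylsilyl)hex-4-en-1-yl]cyclohexa-2,5-dien-1-yl}methanol | OCC1(CC[C@@H](C)/C(C)=C\C[Si](C)(C)C)C=CCC=C1 | intermediate
15 | tert-butyl({1-[(3R,4Z)-3,4-dimethyl-6-(trimethylsilyl)hex-4-en-1-yl]cyclohexa-2,5-dien-1-yl}methoxy)dimethylsilane | CC(C)(C)[Si](C)(C)OCC1(CC[C@@H](C)/C(C)=C\C[Si](C)(C)C)C=CCC=C1 | intermediate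
16 | 4-{[(tert-butyldimethylsilyl)oxy]methyl}-4-[(3R,4Z)-3,4-dimethyl-6-(trimethylsilyl)hex-4-en-1-yl]cyclohexa-2,5-dien-1-one | CC(C)(C)[Si](C)(C)OCC1(CC[C@@H](C)/C(C)=C\C[Si](C)(C)C)C=CC(=O)C=C1 | intermediate
17 | (4aS,7R,8S,8aR)-4a-{[(tert-butyldimethylsilyl)oxy]methyl}-8-ethenyl-7,8-dimethyl-4a,5,6,7,8,8a-hexahydronaphthalen-2(1H)-one (cis-fused; C19 trans to both methyls, methyls cis) | CC(C)(C)[Si](C)(C)OC[C@]12CC[C@@H](C)[C@](C)(C=C)[C@H]1CC(=O)C=C2 | intermediate
18 | 3,4-epoxide of 17 (epoxide face not assigned, other centres as in 17) | CC(C)(C)[Si](C)(C)OC[C@]12CC[C@@H](C)[C@](C)(C=C)[C@H]1CC(=O)C3OC23 | intermediate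
19 | (4aR,5S,6R,8aS)-8a-{[(tert-butyldimethylsilyl)oxy]methyl}-5-ethenyl-5,6-dimethyl-1,4,4a,5,6,7,8,8a-octahydronaphthalen-1-ol (carbinol epimers) | CC(C)(C)[Si](C)(C)OC[C@]12CC[C@@H](C)[C@](C)(C=C)[C@H]1CC=CC2O | intermediate
20 | (4aR,5S,6R,8aS)-8a-{[(tert-butyldimethylsilyl)oxy]methyl}-5-ethenyl-5,6-dimethyl-4a,5,6,7,8,8a-hexahydronaphthalen-1(4H)-one | CC(C)(C)[Si](C)(C)OC[C@]12CC[C@@H](C)[C@](C)(C=C)[C@H]1CC=CC2=O | intermediate
21 | potassium dienolate of 20 (C1=C2–C3=C4–O⁻) | CC(C)(C)[Si](C)(C)OC[C@]12CC[C@@H](C)[C@](C)(C=C)[C@H]1C=CC=C2[O-].[K+] | intermediate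
22 | (4aR,5S,6R,8aS)-8a-{[(tert-butyldimethylsilyl)oxy]methyl}-5-ethenyl-5,6-dimethyl-4a,5,6,7,8,8a-hexahydronaphthalen-1-yl trifluoromethanesulfonate | CC(C)(C)[Si](C)(C)OC[C@]12CC[C@@H](C)[C@](C)(C=C)[C@H]1C=CC=C2OS(=O)(=O)C(F)(F)F | intermediate
23 | 2-(trimethylsilyl)ethyl (4aR,5S,6R,8aR)-8a-{[(tert-butyldimethylsilyl)oxy]methyl}-5-ethenyl-5,6-dimethyl-4a,5,6,7,8,8a-hexahydronaphthalene-1-carboxylate | CC(C)(C)[Si](C)(C)OC[C@]12CC[C@@H](C)[C@](C)(C=C)[C@H]1C=CC=C2C(=O)OCC[Si](C)(C)C | intermediate
24 | 3-bromofuran | Brc1ccoc1 | starting material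
25 | B-alkyl-9-BBN adduct of 23 (boron on C12) | CC(C)(C)[Si](C)(C)OC[C@]12CC[C@@H](C)[C@](C)(CCB3C4CCCC3CCC4)[C@H]1C=CC=C2C(=O)OCC[Si](C)(C)C | intermediate
26 | 2-(trimethylsilyl)ethyl (4aR,5S,6R,8aR)-8a-{[(tert-butyldimethylsilyl)oxy]methyl}-5-[2-(furan-3-yl)ethyl]-5,6-dimethyl-4a,5,6,7,8,8a-hexahydronaphthalene-1-carboxylate | CC(C)(C)[Si](C)(C)OC[C@]12CC[C@@H](C)[C@](C)(CCc3ccoc3)[C@H]1C=CC=C2C(=O)OCC[Si](C)(C)C | intermediate
27 | 2-(trimethylsilyl)ethyl (1(10)Z,2Z,4E,8R,9S)-19-[(tert-butyldimethylsilyl)oxy]-15,16-epoxy-5,10-seco-cleroda-1(10),2,4,13(16),14-pentaen-18-oate | CC(C)(C)[Si](C)(C)OC/C1=C(C(=O)OCC[Si](C)(C)C)\C=C/C=C\[C@@](C)(CCc2ccoc2)[C@H](C)CC1 | intermediate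
28 | 2-(trimethylsilyl)ethyl (1Z,3E,8R,9R)-19-[(tert-butyldimethylsilyl)oxy]-15,16-epoxy-5,10-seco-cleroda-1,3,5(19),13(16),14-pentaen-18-oate (C5=C19 geometry not controlled) | C[Si](C)(C)CCOC(=O)/C1=C/C=C\C[C@@](C)(CCc2ccoc2)[C@H](C)CCC1=CO[Si](C)(C)C(C)(C)C | intermediate
29 | (1Z,3E,8R,9R)-15,16-epoxy-19-oxo-5,10-seco-cleroda-1,3,13(16),14-tetraen-18-oic acid (C5 epimers) | OC(=O)/C1=C/C=C\C[C@@](C)(CCc2ccoc2)[C@H](C)CCC1C=O | intermediate
30 | (1Z,3E,8R,9R)-15,16-epoxy-5,10-seco-cleroda-1,3,5(19),13(16),14-pentaen-18,19-olide (enol lactone) | O=C1/C(=C/C=C\C[C@@](C)(CCc2ccoc2)[C@H](C)CC3)C3=CO1 | intermediate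
31 | lithium (Z)-enolate of methyl (1Z,3E,8R,9R)-15,16-epoxy-19-oxo-5,10-seco-cleroda-1,3,13(16),14-tetraen-18-oate | COC(=O)/C1=C/C=C\C[C@@](C)(CCc2ccoc2)[C@H](C)CC\C1=C\[O-].[Li+] | intermediate
32 | methyl (1Z,3E,5(19)Z,8R,9R)-19-acetoxy-15,16-epoxy-5,10-seco-cleroda-1,3,5(19),13(16),14-pentaen-18-oate (CNP0318171.1) | COC(=O)/C1=C/C=C\C[C@@](C)(CCc2ccoc2)[C@H](C)CC\C1=C\OC(C)=O | target

**Step count and risks**

Total step count: 20. Longest linear sequence: 20 steps (1 → 32); benzoic acid 11 and 3‑bromofuran 24 enter in single steps.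

The three steps most likely to fail are step 17, step 10 and step 19.

Step 17. Thermal disrotatory re‑closure of triene 27 to a trans‑fused diene may outpace the [1,7]‑hydrogen shift. Conrotation in the non‑accordant sense would instead place C6 inward and deliver a C6 hydrogen to C10. The fallback sets out from the cold photolysate containing 27 and replaces the neutral sigmatropic shift by an oxy‑anion‑accelerated one. TBAF is added at −78 → −20 °C, so that O‑desilylation gives the C19 alkoxide of the hydroxy seco‑triene F4. The alkoxide weakens the adjacent C19–H bond, so the hydrogen shift should run well below the re‑closure temperature and give the aldehyde enolate directly. Warming with the excess fluoride then removes the 2‑(trimethylsilyl)ethyl ester, and acidic work‑up rejoins the route at 29.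

Step 10. The Lewis acid may trigger dienone–phenol rearrangement or protodesilylation before the C–C bond forms, or facial control at C9 may be incomplete. The fallback sets out from 16 and changes the nucleophile from an allylsilane to an enamine. Protodesilylation (TFA, CH2Cl2, 0 °C, SE2′) should give the terminal alkene F1 as C9 epimers. OsO4/NaIO4 then cleaves only the electron‑rich vinyl group to the α‑branched aldehyde F2. An amine‑catalysed intramolecular Michael addition (pyrrolidine/AcOH or a primary amine catalyst; desymmetrising enamine addition to the cyclohexadienone) should close ring B to the keto aldehyde F3. Its stereochemical course rests on the same chair with C8–H eclipsing the enamine double bond. Chemoselective Wittig methylenation of the aldehyde (Ph3P=CH2, −78 °C) comes back to the route at 17.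

Step 19. Base may move the β,γ‑double bond of aldehyde 29 into conjugation (C5=C4), or the activated acid may oligomerise before the enol oxygen is acylated. The fallback sets out from 29 and replaces the ring constraint by chelation. Methylation with TMSCHN2 gives the aldehyde methyl ester F5. Soft enolisation with MgBr2·OEt2/Et3N should form the magnesium (Z)‑enolate held between the enolate oxygen and the ester carbonyl, and Ac2O should acetylate it on oxygen. This arrives directly at 32 without 30 and 31.

**Further compounds**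

F1 | step 10 | 4-{[(tert-butyldimethylsilyl)oxy]methyl}-4-[(3R)-3,4-dimethylhex-5-en-1-yl]cyclohexa-2,5-dien-1-one (C4′ epimers) | CC(C)(C)[Si](C)(C)OCC1(CC[C@@H](C)C(C)C=C)C=CC(=O)C=C1
F2 | step 10 | (3R)-5-(1-{[(tert-butyldimethylsilyl)oxy]methyl}-4-oxocyclohexa-2,5-dien-1-yl)-2,3-dimethylpentanal (C2 epimers) | CC(C)(C)[Si](C)(C)OCC1(CC[C@@H](C)C(C)C=O)C=CC(=O)C=C1
F3 | step 10 | cis-fused keto aldehyde (17 with CHO in place of the C9 vinyl group) | CC(C)(C)[Si](C)(C)OC[C@]12CC[C@@H](C)[C@](C)(C=O)[C@H]1CC(=O)C=C2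
F4 | step 17 | 2-(trimethylsilyl)ethyl (1(10)Z,2Z,4E,8R,9S)-19-hydroxy-15,16-epoxy-5,10-seco-cleroda-1(10),2,4,13(16),14-pentaen-18-oate (formed as its alkoxide) | OC/C1=C(C(=O)OCC[Si](C)(C)C)\C=C/C=C\[C@@](C)(CCc2ccoc2)[C@H](C)CC1
F5 | step 19 | methyl (1Z,3E,8R,9R)-15,16-epoxy-19-oxo-5,10-seco-cleroda-1,3,13(16),14-tetraen-18-oate (C5 epimers) | COC(=O)/C1=C/C=C\C[C@@](C)(CCc2ccoc2)[C@H](C)CCC1C=O
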